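Numbering used throughout: five-membered ring C1 (quaternary, CH3)–C2=C3–C4 (isopropyl carbinol)–C5 (ring-fusion CH); seven-membered ring C1–C5–C6 (ester carbinol)–C7–C8 (methyl carbinol)–C9–C10.
Feature: C4, C5 and C1 are contiguous and correspond to the carbonyl, α- and β-carbon of a 3-alkylcyclopent-2-enone, so the C1–CH3 and C5–C6 bonds can both be made across C1=C5 in one flask.
Late stage: vanillate ester at C6 last; C8 carbinol from a C7=C8 epoxide opened by hydride; C4 carbinol by isopropyl addition to a C4 ketone; C2=C3 by dehydrogenation of that ketone.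
Seven-membered ring: ring-closing metathesis at C7=C8 between the acrolein-derived vinyl group on C6 and the isopropenyl end of the C1 side chain.
Ring order: the five-membered ring is present from the start (3-ethoxycyclopentenone); the seven-membered ring is closed second.

Key step: step 2

Remark: the sense of induction of the copper catalyst is assumed to follow the ligand antipode, so the antipode that delivers methyl to the Re face of the β-carbon is the one used.

Step 1
Reactants: 1 3-ethoxycyclopent-2-en-1-one; 2 4-bromo-2-methylbut-1-ene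
Product: 5 3-(3-methylbut-3-en-1-yl)cyclopent-2-en-1-one, via Grignard reagent 3 (not isolated), via magnesium alkoxide adduct 4 (not isolated)
Conditions: 2, Mg, I2 (cat.), THF, rt to 40 °C; then 1, 0 °C; then 1 M HCl, rt
Reagents that add atoms: water, O (carbonyl oxygen of 5); magnesium, [Mg] (kept only in intermediates 3 and 4)
Why: Grignard 1,2-addition to the vinylogous ester followed by acid hydrolysis and dehydration (Stork–Danheiser-type carbonyl transposition) is a standard entry to 3-alkylcyclopentenones, and no stereocentre is formed.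

Step 2
Reactants: 5 3-(3-methylbut-3-en-1-yl)cyclopent-2-en-1-one; 6 trimethylaluminium; 7 acrolein
Product: 9 (2S,3S)-2-[(1S)-1-hydroxyprop-2-en-1-yl]-3-methyl-3-(3-methylbut-3-en-1-yl)cyclopentan-1-one, via dimethylaluminium enolate 8 (not isolated)
Conditions: Cu(O2CC4H3S) (copper thiophene-2-carboxylate, 5 mol %), O,O'-(1,1'-binaphthyl-2,2'-diyl) N,N-bis(1-phenylethyl)phosphoramidite (10 mol %), Me3Al (1.3 equiv), Et2O, −30 °C; then acrolein (3 equiv), −78 °C; aq. potassium sodium tartrate
Reagents that add atoms: trimethylaluminium (6), C[Al](C)C; acrolein (7), C=CC=O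
Why: Methyl passes from aluminium to the ligand-bound monovalent copper centre, which adds it to the Re face of the β-carbon (C1) of 5 and releases the dimethylaluminium enolate 8; the enolate, with aluminium as internal Lewis acid, then adds 1,2 to acrolein at C5, the whole being the known copper-catalysed asymmetric conjugate addition of trialkylaluminium reagents to 3-substituted cyclopentenones with aldol capture of the aluminium enolate. No ring is closed; C1–CH3 and C5–C6 are formed across the former C1=C5 bond. C1 (S) is set by the chiral ligand on copper. The ring fixes the enolate in the E geometry, so the aluminium-bridged Zimmerman–Traxler chair with the vinyl group equatorial should give the anti aldol, which is the C5 (S)/C6 (S) relation of the target. The step also needs bond formation at C5 on the face syn to the new methyl group and anti to the longer 3-methylbut-3-enyl chain (C6 trans to C10, the later trans ring fusion); only the size difference of the two groups on the neighbouring quaternary carbon secures this, so the bias is expected to be modest and the minor facial isomer is to be removed by chromatography. Carbonyl rather than conjugate attack on acrolein is secured by the oxophilic aluminium enolate at −78 °C.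

Step 3
Reactants: 9 (2S,3S)-2-[(1S)-1-hydroxyprop-2-en-1-yl]-3-methyl-3-(3-methylbut-3-en-1-yl)cyclopentan-1-one
Product: 10 (2S,3S)-2-[(1S)-1-(tert-butyldimethylsilyloxy)prop-2-en-1-yl]-3-methyl-3-(3-methylbut-3-en-1-yl)cyclopentan-1-one
Conditions: TBSOTf (1.1 equiv), 2,6-lutidine, CH2Cl2, −78 °C
Reagents that add atoms: tert-butyldimethylsilyl trifluoromethanesulfonate, CC(C)(C)[Si](C)(C)OS(=O)(=O)C(F)(F)F
Why: O-silylation with a silyl triflate and a hindered pyridine base is fast at low temperature and too weakly basic to cause retro-aldol cleavage or epimerisation at C5, and no stereocentre is formed.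

Step 4
Reactants: 10 (2S,3S)-2-[(1S)-1-(tert-butyldimethylsilyloxy)prop-2-en-1-yl]-3-methyl-3-(3-methylbut-3-en-1-yl)cyclopentan-1-one
Product: 11 (3aS,8S,8aS)-8-(tert-butyldimethylsilyloxy)-3a,6-dimethyl-3,3a,4,5,8,8a-hexahydroazulen-1(2H)-one
Conditions: second-generation Grubbs catalyst RuCl2(=CHPh)(PCy3)(H2IMes) (5 mol %), CH2Cl2 (5 mM), 40 °C
Reagents that add atoms: none
Why: Ring-closing metathesis of the vinyl group with the 1,1-disubstituted alkene closes the seven-membered ring as the trisubstituted C7=C8 cycloheptene with loss of ethene; the trans ring fusion follows from the trans arrangement of C6 and C10 set in step 2 and no stereocentre is touched.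

Step 5
Reactants: 11 (3aS,8S,8aS)-8-(tert-butyldimethylsilyloxy)-3a,6-dimethyl-3,3a,4,5,8,8a-hexahydroazulen-1(2H)-one
Product: 13 (3aS,8S,8aS)-8-(tert-butyldimethylsilyloxy)-3a,6-dimethyl-4,5,8,8a-tetrahydroazulen-1(3aH)-one, via trimethylsilyl enol ether 12 (not isolated)
Conditions: LiN(iPr)2, Me3SiCl (in situ quench), THF, −78 °C; then Pd(OAc)2 (1.1 equiv), MeCN, rt
Reagents that add atoms: chlorotrimethylsilane, C[Si](C)(C)Cl (kept only in intermediate 12)
Why: Saegusa–Ito oxidation, in which kinetic deprotonation takes the C3 methylene and not the hindered C5 methine and divalent palladium then dehydrosilylates the enol ether to the C2=C3 enone, leaving C1, C5 and C6 untouched.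

Step 6
Reactants: 13 (3aS,8S,8aS)-8-(tert-butyldimethylsilyloxy)-3a,6-dimethyl-4,5,8,8a-tetrahydroazulen-1(3aH)-one
Product: 14 7,8-epoxide of 13 with the epoxide oxygen cis to the C1 methyl group and trans to the C6 silyloxy group (skeleton descriptors 1S,5S,6R,7S,8R)
Conditions: mCPBA (1.2 equiv), NaHCO3, CH2Cl2, 0 °C
Reagents that add atoms: 3-chloroperoxybenzoic acid, OOC(=O)c1cccc(Cl)c1
Why: Prilezhaev epoxidation takes the electron-rich trisubstituted C7=C8 alkene and not the electron-poor enone alkene, and the peracid should approach the outer face of the chair cycloheptene, the face of the C1 methyl group and anti to the C6 silyloxy group, which sets C7 and C8 with the oxygen on the face needed for the C8 carbinol.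

Step 7
Reactants: 14 7,8-epoxide of 13
Product: 15 isopropyl adduct of 14 at C4, with the C4 hydroxyl cis to the C1 methyl group and the isopropyl group cis to the C5 hydrogen (skeleton descriptors 1S,4S,5S,6R,7S,8R)
Conditions: CeCl3 (dried), i-PrMgCl, THF, −78 °C; then 14, −78 °C; aq. NH4Cl
Reagents that add atoms: isopropylmagnesium chloride, CC(C)[Mg]Cl
Why: Organocerium 1,2-addition, which is weakly basic and avoids conjugate addition and enolisation, should occur on the carbonyl face of the C5 hydrogen, away from the axial C1 methyl group and the C5–C6 bond, and so place the C4 hydroxyl cis to the C1 methyl group as required.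

Step 8
Reactants: 15 isopropyl adduct of 14 (epoxy alcohol)
Product: 16 (1S,3aS,6R,8S,8aS)-8-(tert-butyldimethylsilyloxy)-3a,6-dimethyl-1-(propan-2-yl)-1,3a,4,5,6,7,8,8a-octahydroazulene-1,6-diol
Conditions: LiBHEt3 (5 equiv), THF, 0 °C to 40 °C; aq. NH4Cl
Reagents that add atoms: none
Why: Hydride opening of a trisubstituted epoxide by LiBHEt3 is an SN2 attack at the less substituted carbon C7, so the C8–O bond and its configuration are retained and C8 becomes the tertiary carbinol while C7 becomes CH2.

Step 9
Reactants: 16 (1S,3aS,6R,8S,8aS)-8-(tert-butyldimethylsilyloxy)-3a,6-dimethyl-1-(propan-2-yl)-1,3a,4,5,6,7,8,8a-octahydroazulene-1,6-diol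
Product: 17 (1S,3aS,6R,8S,8aS)-3a,6-dimethyl-1-(propan-2-yl)-1,3a,4,5,6,7,8,8a-octahydroazulene-1,6,8-triol
Conditions: n-Bu4NF, THF, rt to 45 °C
Reagents that add atoms: none
Why: Fluoride-mediated cleavage of the secondary silyl ether frees the C6 hydroxyl without affecting any stereocentre.

Step 10
Reactants: 18 vanillic acid (4-hydroxy-3-methoxybenzoic acid)
Product: 19 4-acetoxy-3-methoxybenzoic acid
Conditions: Ac2O, pyridine, rt; aq. HCl work-up
Reagents that add atoms: acetic anhydride, CC(=O)OC(C)=O
Why: O-acetylation masks the phenol for the acylation step, and any mixed anhydride formed at the acid is hydrolysed in the aqueous work-up.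

Step 11
Reactants: 17 (1S,3aS,6R,8S,8aS)-3a,6-dimethyl-1-(propan-2-yl)-1,3a,4,5,6,7,8,8a-octahydroazulene-1,6,8-triol; 19 4-acetoxy-3-methoxybenzoic acid
Product: 21 C6 (azulene C8) 4-acetoxy-3-methoxybenzoate of triol 17, both tertiary hydroxyls free, via acid chloride 20 (not isolated)
Conditions: 19, (COCl)2, DMF (cat.), CH2Cl2, 0 °C to rt, concentrate; then 17, Et3N, DMAP, CH2Cl2, 0 °C to rt
Reagents that add atoms: oxalyl chloride, O=C(Cl)C(=O)Cl (chlorine kept only in intermediate 20)
Why: Acid chloride formation followed by DMAP-catalysed acylation esterifies only the secondary C6 hydroxyl, the two tertiary alcohols being unreactive under these conditions, and C6 keeps its configuration because its C–O bond is not broken.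

Step 12
Reactants: 21 C6 4-acetoxy-3-methoxybenzoate of triol 17
Product: 22 CNP0113302.1, (3S,3aS,4S,6R,8aS)-3,6-dihydroxy-6,8a-dimethyl-3-(propan-2-yl)-3,3a,4,5,6,7,8,8a-octahydroazulen-4-yl 4-hydroxy-3-methoxybenzoate
Conditions: pyrrolidine (3 equiv), CH2Cl2, 0 °C to rt
Reagents that add atoms: none
Why: Aminolysis removes the aryl acetate, which is far more electrophilic than the hindered secondary aroate, and so frees the phenol without touching the C6 ester or the tertiary alcohols.

Compound list
1 | 3-ethoxycyclopent-2-en-1-one | CCOC1=CC(=O)CC1 | starting material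
2 | 4-bromo-2-methylbut-1-ene | CC(=C)CCBr | starting material
3 | (3-methylbut-3-en-1-yl)magnesium bromide | CC(=C)CC[Mg]Br | intermediate
4 | bromomagnesium 3-ethoxy-1-(3-methylbut-3-en-1-yl)cyclopent-2-en-1-olate (racemic 1,2-adduct) | CCOC1=CC(CCC(C)=C)(O[Mg]Br)CC1 | intermediate
5 | 3-(3-methylbut-3-en-1-yl)cyclopent-2-en-1-one | O=C1C=C(CCC(C)=C)CC1 | intermediate
6 | trimethylaluminium | C[Al](C)C | starting material
7 | acrolein (prop-2-enal) | C=CC=O | starting material
8 | dimethylaluminium (3S)-3-methyl-3-(3-methylbut-3-en-1-yl)cyclopent-1-en-1-olate | C[Al](C)OC1=C[C@@](C)(CCC(C)=C)CC1 | intermediate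
9 | (2S,3S)-2-[(1S)-1-hydroxyprop-2-en-1-yl]-3-methyl-3-(3-methylbut-3-en-1-yl)cyclopentan-1-one | O[C@@H](C=C)[C@H]1C(=O)CC[C@]1(C)CCC(C)=C | intermediate
10 | (2S,3S)-2-[(1S)-1-(tert-butyldimethylsilyloxy)prop-2-en-1-yl]-3-methyl-3-(3-methylbut-3-en-1-yl)cyclopentan-1-one | CC(C)(C)[Si](C)(C)O[C@@H](C=C)[C@H]1C(=O)CC[C@]1(C)CCC(C)=C | intermediate
11 | (3aS,8S,8aS)-8-(tert-butyldimethylsilyloxy)-3a,6-dimethyl-3,3a,4,5,8,8a-hexahydroazulen-1(2H)-one | CC(C)(C)[Si](C)(C)O[C@H]1C=C(C)CC[C@@]2(C)CCC(=O)[C@H]12 | intermediate
12 | C3=C4 trimethylsilyl enol ether of 11 (skeleton descriptors 1S,5S,6S) | CC(C)(C)[Si](C)(C)O[C@H]1C=C(C)CC[C@@]2(C)CC=C(O[Si](C)(C)C)[C@H]12 | intermediate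
13 | (3aS,8S,8aS)-8-(tert-butyldimethylsilyloxy)-3a,6-dimethyl-4,5,8,8a-tetrahydroazulen-1(3aH)-one | CC(C)(C)[Si](C)(C)O[C@H]1C=C(C)CC[C@@]2(C)C=CC(=O)[C@H]12 | intermediate
14 | 7,8-epoxide of 13, epoxide oxygen cis to the C1 methyl group and trans to the C6 silyloxy group (skeleton descriptors 1S,5S,6R,7S,8R) | CC(C)(C)[Si](C)(C)O[C@H]1[C@@H]3O[C@]3(C)CC[C@@]2(C)C=CC(=O)[C@H]12 | intermediate
15 | C4 isopropyl carbinol from 14, hydroxyl cis to the C1 methyl group, with C2=C3, the 7,8-epoxide and the C6 silyl ether retained (skeleton descriptors 1S,4S,5S,6R,7S,8R) | CC(C)(C)[Si](C)(C)O[C@H]1[C@@H]3O[C@]3(C)CC[C@@]2(C)C=C[C@@](O)(C(C)C)[C@H]12 | intermediate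
16 | (1S,3aS,6R,8S,8aS)-8-(tert-butyldimethylsilyloxy)-3a,6-dimethyl-1-(propan-2-yl)-1,3a,4,5,6,7,8,8a-octahydroazulene-1,6-diol | CC(C)(C)[Si](C)(C)O[C@H]1C[C@](C)(O)CC[C@@]2(C)C=C[C@@](O)(C(C)C)[C@H]12 | intermediate
17 | (1S,3aS,6R,8S,8aS)-3a,6-dimethyl-1-(propan-2-yl)-1,3a,4,5,6,7,8,8a-octahydroazulene-1,6,8-triol | O[C@H]1C[C@](C)(O)CC[C@@]2(C)C=C[C@@](O)(C(C)C)[C@H]12 | intermediate
18 | vanillic acid (4-hydroxy-3-methoxybenzoic acid) | COc1cc(C(=O)O)ccc1O | starting material
19 | 4-acetoxy-3-methoxybenzoic acid | COc1cc(C(=O)O)ccc1OC(C)=O | intermediate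
20 | 4-acetoxy-3-methoxybenzoyl chloride | COc1cc(C(=O)Cl)ccc1OC(C)=O | intermediate
21 | C6 (azulene C8) 4-acetoxy-3-methoxybenzoate of triol 17 | COc1cc(C(=O)O[C@H]2C[C@](C)(O)CC[C@@]3(C)C=C[C@@](O)(C(C)C)[C@H]23)ccc1OC(C)=O | intermediate
22 | CNP0113302.1, (3S,3aS,4S,6R,8aS)-3,6-dihydroxy-6,8a-dimethyl-3-(propan-2-yl)-3,3a,4,5,6,7,8,8a-octahydroazulen-4-yl 4-hydroxy-3-methoxybenzoate | COc1cc(C(=O)O[C@H]2C[C@](C)(O)CC[C@@]3(C)C=C[C@@](O)(C(C)C)[C@H]23)ccc1O | target

Total step count: 12. Longest linear sequence: 11 steps (steps 1–9, 11 and 12, from 1 and 2 to 22); step 10 is a one-step side branch from vanillic acid.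

Steps most likely to fail

Step 2. The dimethylaluminium enolate is a weak nucleophile, so aldol capture may lag behind methyl transfer from residual trimethylaluminium to acrolein and behind acrolein oligomerisation. In addition, the facial discrimination at C5 between the methyl group and the 3-methylbut-3-enyl chain on C1 may be low. The fallback separates the two bond formations and sets out from 5. The same copper-catalysed methyl addition is run and the enolate is quenched with Me3SiOTf to give the isolable enol ether (S)-trimethyl{[3-methyl-3-(3-methylbut-3-en-1-yl)cyclopent-1-en-1-yl]oxy}silane F1. MeLi in THF at 0 °C cleaves this to the lithium enolate F2, free of copper and aluminium, and ZnCl2 converts it to the chlorozinc enolate F3. Acrolein is then added at −78 °C and the mixture warmed to −20 °C. Under these reversible, chelate-controlled conditions the anti aldol with C6 trans to the longer chain should accumulate; the route is rejoined at 9.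

Step 7. The branched nucleophile carries β-hydrogens and may reduce the hindered ketone, or enolise it at C5 with subsequent loss of the C6 silanolate, instead of adding. The fallback sets out from 14. Isopropenylmagnesium bromide with CeCl3 (THF, −78 °C) adds the smaller sp2 nucleophile to the same carbonyl face and gives the isopropenyl carbinol F4. Hydrogenation with RhCl(PPh3)3 and H2 (benzene, rt) should then saturate the exposed 1,1-disubstituted alkene and leave the C2=C3 ring alkene, which is flanked by two fully substituted carbons; the route is rejoined at 15.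

Step 8. Hydride delivery to C7 may be slow or incomplete, because the rear side of the C7–O bond lies on the inner face of the ring next to the C6 silyl ether and the axial C5 hydrogen; forcing the reaction by heating risks loss of the silyl group. The fallback sets out from 15. n-Bu4NF first removes the silyl group to give the epoxy diol F5. NaAlH2(OCH2CH2OMe)2 (THF, 0 °C to rt) then delivers hydride intramolecularly from the C6 alkoxyaluminate to C7, the known 1,3-diol-forming reduction of 2,3-epoxy alcohols. This gives triol 17 directly, so the route is rejoined at 17 and step 9 is not needed.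

Further compounds
F1 | step 2 | (S)-trimethyl{[3-methyl-3-(3-methylbut-3-en-1-yl)cyclopent-1-en-1-yl]oxy}silane | C[Si](C)(C)OC1=C[C@@](C)(CCC(C)=C)CC1
F2 | step 2 | lithium (3S)-3-methyl-3-(3-methylbut-3-en-1-yl)cyclopent-1-en-1-olate | [Li]OC1=C[C@@](C)(CCC(C)=C)CC1
F3 | step 2 | chlorozinc (3S)-3-methyl-3-(3-methylbut-3-en-1-yl)cyclopent-1-en-1-olate | Cl[Zn]OC1=C[C@@](C)(CCC(C)=C)CC1
F4 | step 7 | C4 isopropenyl carbinol from 14 (prop-1-en-2-yl in place of the isopropyl group of 15, same configuration) | CC(C)(C)[Si](C)(C)O[C@H]1[C@@H]3O[C@]3(C)CC[C@@]2(C)C=C[C@@](O)(C(C)=C)[C@H]12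
F5 | step 8 | epoxy diol: 15 without the silyl group (free C6 hydroxyl) | O[C@H]1[C@@H]3O[C@]3(C)CC[C@@]2(C)C=C[C@@](O)(C(C)C)[C@H]12
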